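**Plan**

Atom numbers (germacrane style): C1H=C10(CH3)–C9H2–C8H2–C7H(i-Pr)–C6H(OAc)–C5H=C4(CH3)–C3H(O-angeloyl)–C2H2–C1. The only ring is the ten-membered carbocycle C1–C10.
Enabling feature: O–C3–C4(CH3)=C5–C6–O is a cis-2-ene-1,4-dioxy unit. C3 is therefore an allylic carbinol carbon on the sp2 atom C4, the Z bond turns C3 and C6 (and so both chain ends) to one side, and four sp2 ring atoms thin out transannular contacts.
Cuts, in retrosynthetic order: angelate C–O at O3; ring bond C3–C4 (Z-alkenyl iodide plus aldehyde); C9–C10 (sp3–sp2 cross-coupling); C6–C7 (allylboration of but-2-ynal).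
Forward: a four-carbon and a six-carbon block give C6–C7, and a five-carbon block is joined at C9–C10. The alkyne becomes the Z-iodoalkene through a temporary five-membered O–Al–C4=C5–C6 ring. The ring is closed last at C3–C4 and O3 is then esterified.
Stereochemistry: C6/C7 come from a reagent-controlled anti allylboration, E C1=C10 from syn hydrozirconation, and Z C4=C5 from the aluminacycle. C3 is set from C6 by allylic 1,3-strain inside the closing ring, and the angelate geometry comes from angelic acid.

Key step: step 10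

Remark: the SMILES is read as 3S,6R,7S, 1(10)E, 4Z with a (Z)-2-methylbut-2-enoate (angelate). But-2-ynal is made fresh because it keeps poorly.

**Step 1**
Reactants: 1 pent-3-yn-1-ol
Product: 2 tert-butyl(dimethyl)(pent-3-yn-1-yloxy)silane
Conditions: TBSCl, imidazole, DMF, 0 °C to rt
Reagents that add atoms: tert-butyl(chloro)dimethylsilane (TBSCl) C[Si](C)(Cl)C(C)(C)C
Why: Routine imidazole-promoted silyl ether formation masks the primary hydroxyl that is to become the C3 aldehyde and survives the hydride, borane and palladium steps.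

**Step 2**
Reactants: 2 tert-butyl(dimethyl)(pent-3-yn-1-yloxy)silane
Product: 4 tert-butyl{[(3E)-4-iodopent-3-en-1-yl]oxy}dimethylsilane, via alkenylzirconocene chloride 3 (not isolated)
Conditions: Cp2Zr(H)Cl (excess), THF, rt to 40 °C; I2, THF, −78 to 0 °C
Reagents that add atoms: iodine [I][I]
Why: Hydrozirconation–iodinolysis: syn addition of Zr–H, equilibration by excess Cp2Zr(H)Cl towards zirconium on the less hindered methyl-bearing carbon (3) and iodinolysis with retention should give the E iodide that encodes the C1=C10 geometry.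

**Step 3**
Reactants: 5 but-2-yn-1-ol
Product: 6 but-2-ynal
Conditions: MnO2 (activated), CH2Cl2, rt; filtered, dried solution used directly
Reagents that add atoms: none
Why: Heterogeneous MnO2 oxidation is selective for propargylic alcohols and stops at the aldehyde, which is volatile and is therefore used in solution.

**Step 4**
Reactants: 7 (E)-4-methylpent-2-ene; 8 (+)-B-methoxydiisopinocampheylborane; 6 but-2-ynal
Product: 12 (4R,5R)-5-(propan-2-yl)hept-6-en-2-yn-4-ol, via E-allylpotassium 9 (not isolated), via E-allylborane 10 (not isolated), via borinate ester 11 (not isolated)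
Conditions: 7, n-BuLi, KOt-Bu, THF, −78 to −50 °C; 8, −78 °C; BF3·OEt2, −78 °C; 6, −78 °C; NaOH, H2O2, 0 °C to rt
Reagents that add atoms: none
Why: Brown crotylboration extended to an isopropyl-bearing allyl unit: Schlosser-base metalation of the allylic methyl group keeps the E geometry at low temperature (9), E-allylborane 10 reacts through a closed chair transition state that places OH and i-Pr anti (C6/C7), and the isopinocampheyl groups derived from (−)-α-pinene should select the aldehyde face that gives 6R.

**Step 5**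
Reactants: 12 (4R,5R)-5-(propan-2-yl)hept-6-en-2-yn-4-ol; 4 tert-butyl{[(3E)-4-iodopent-3-en-1-yl]oxy}dimethylsilane
Product: 14 (4R,5S,8E)-11-{[tert-butyl(dimethyl)silyl]oxy}-8-methyl-5-(propan-2-yl)undec-8-en-2-yn-4-ol, via O-boryl trialkylborane 13 (not isolated)
Conditions: 12, 9-BBN-H (2.2 equiv), THF, 0 °C to rt; then 4, PdCl2(dppf) (dppf = 1,1'-bis(diphenylphosphino)ferrocene), AsPh3, Cs2CO3, DMF–H2O, rt
Reagents that add atoms: none
Why: B-alkyl Suzuki–Miyaura coupling: 9-BBN-H silences the O–H as a borinate and adds to the monosubstituted alkene much faster than to the internal branched alkyne (13), and the sp3–sp2 coupling proceeds with retention at the alkenyl iodide, so the E C1=C10 bond is carried over.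

**Step 6**
Reactants: 14 (4R,5S,8E)-11-{[tert-butyl(dimethyl)silyl]oxy}-8-methyl-5-(propan-2-yl)undec-8-en-2-yn-4-ol
Product: 16 (2Z,4R,5S,8E)-11-{[tert-butyl(dimethyl)silyl]oxy}-2-iodo-8-methyl-5-(propan-2-yl)undeca-2,8-dien-4-ol, via cyclic alkenylalanate 15 (not isolated)
Conditions: NaAlH2(OCH2CH2OCH3)2, THF, 0 °C to rt; I2, THF, −78 to 0 °C
Reagents that add atoms: iodine [I][I]
Why: Hydroxyl-directed trans-hydroalumination–iodinolysis of a propargylic alcohol: the aluminium alkoxide delivers hydride to C5 and closes the five-membered O–Al–C4=C5–C6 ring of 15, a temporary ring that forces the C4–metal bond cis to C6, so iodinolysis with retention should give only the Z iodide.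

**Step 7**
Reactants: 16 (2Z,4R,5S,8E)-11-{[tert-butyl(dimethyl)silyl]oxy}-2-iodo-8-methyl-5-(propan-2-yl)undeca-2,8-dien-4-ol
Product: 17 (2Z,4R,5S,8E)-11-{[tert-butyl(dimethyl)silyl]oxy}-2-iodo-8-methyl-5-(propan-2-yl)undeca-2,8-dien-4-yl acetate
Conditions: Ac2O, pyridine, 4-(dimethylamino)pyridine (cat.), CH2Cl2, 0 °C to rt
Reagents that add atoms: acetic anhydride CC(=O)OC(C)=O
Why: Standard nucleophile-catalysed acetylation installs the C6 acetate of the target early, so that it also serves as the only protecting group at O6.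

**Step 8**
Reactants: 17 (2Z,4R,5S,8E)-11-{[tert-butyl(dimethyl)silyl]oxy}-2-iodo-8-methyl-5-(propan-2-yl)undeca-2,8-dien-4-yl acetate
Product: 18 (2Z,4R,5S,8E)-11-hydroxy-2-iodo-8-methyl-5-(propan-2-yl)undeca-2,8-dien-4-yl acetate
Conditions: HF·pyridine, pyridine, THF, 0 °C to rt
Reagents that add atoms: none
Why: Fluoride-driven desilylation under buffered conditions removes the primary silyl ether without touching the allylic acetate or the alkenyl iodide.

**Step 9**
Reactants: 18 (2Z,4R,5S,8E)-11-hydroxy-2-iodo-8-methyl-5-(propan-2-yl)undeca-2,8-dien-4-yl acetate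
Product: 19 (2Z,4R,5S,8E)-2-iodo-8-methyl-11-oxo-5-(propan-2-yl)undeca-2,8-dien-4-yl acetate
Conditions: Dess–Martin periodinane, CH2Cl2, 0 °C to rt; used at once
Reagents that add atoms: none
Why: Dess–Martin oxidation works under near-neutral conditions and should deliver the β,γ-unsaturated aldehyde without migration of the C1=C10 bond into conjugation.

**Step 10**
Reactants: 19 (2Z,4R,5S,8E)-2-iodo-8-methyl-11-oxo-5-(propan-2-yl)undeca-2,8-dien-4-yl acetate
Product: 22 (1R,2Z,4S,6E,10S)-4-hydroxy-3,7-dimethyl-10-(propan-2-yl)cyclodeca-2,6-dien-1-yl acetate, via alkenylchromium dichloride 20 (not isolated), via chromium alkoxide 21 (not isolated)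
Conditions: CrCl2 (10 equiv), NiCl2 (1 mol % of the CrCl2), degassed DMSO–THF, slow addition of 19 to ca. 2 mM, rt; aqueous work-up
Reagents that add atoms: none
Why: CrCl2 reduces NiCl2 to zerovalent nickel, which inserts into the C4–I bond with retention and hands the alkenyl group to trivalent chromium (20), and this weakly basic, oxophilic nucleophile adds to the C3 aldehyde to give alkoxide 21, hydrolysed to 22 on work-up. The closest known reaction type is the intramolecular Nozaki–Hiyama–Kishi reaction, established for nine- to twelve-membered carbocycles. The ten-membered ring closes in a 10-exo-trig 1,2-addition, helped by the Z C4=C5 bond that already holds C3 and C6 cis and by the E C1=C10 bond that stiffens the six-atom bridge. The new stereocentre C3 is controlled by C6: allylic 1,3-strain across the Z alkene keeps H6 and the aldehyde hydrogen in the alkene plane facing each other, the C7 and C2 arms must leave on one common face to be spanned by C8–C9–C10=C1, and both oxygen atoms therefore end on the other face, which is the 3S,6R series. The step needs closure to beat oligomerisation (slow addition, high dilution), retention of the Z geometry (trisubstituted alkenylchromium species hold their configuration) and selectivity for aldehyde addition over attack on the acetate or enolisation of the β,γ-unsaturated aldehyde (low basicity of the organochromium reagent).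

**Step 11**
Reactants: 22 (1R,2Z,4S,6E,10S)-4-hydroxy-3,7-dimethyl-10-(propan-2-yl)cyclodeca-2,6-dien-1-yl acetate; 23 angelic acid [(Z)-2-methylbut-2-enoic acid]
Product: 25 (1R,2Z,4S,6E,10S)-3,7-dimethyl-4-{[(2Z)-2-methylbut-2-enoyl]oxy}-10-(propan-2-yl)cyclodeca-2,6-dien-1-yl acetate (target), via mixed anhydride 24 (not isolated)
Conditions: 23, 2,4,6-trichlorobenzoyl chloride, Et3N, toluene, rt; then 22, toluene, 75 °C
Reagents that add atoms: none
Why: Yamaguchi-type mixed-anhydride esterification run without a nucleophilic catalyst avoids the addition–elimination pathway that turns angelates into tiglates, the alcohol attacking the less hindered angeloyl carbonyl of 24 with no change at C3.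

**Compound list**

1 | pent-3-yn-1-ol | CC#CCCO | starting material
2 | tert-butyl(dimethyl)(pent-3-yn-1-yloxy)silane | CC#CCCO[Si](C)(C)C(C)(C)C | intermediate
3 | (E)-alkenylzirconocene chloride, Zr on the methyl-bearing carbon (not isolated) | C/C(=C\CCO[Si](C)(C)C(C)(C)C)[Zr](Cl)(C1C=CC=C1)C1C=CC=C1 | intermediate
4 | tert-butyl{[(3E)-4-iodopent-3-en-1-yl]oxy}dimethylsilane | C/C(I)=C\CCO[Si](C)(C)C(C)(C)C | intermediate
5 | but-2-yn-1-ol | CC#CCO | starting material
6 | but-2-ynal | CC#CC=O | intermediate
7 | (E)-4-methylpent-2-ene | C/C=C/C(C)C | starting material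
8 | (+)-B-methoxydiisopinocampheylborane, from (−)-α-pinene | COB([C@H]1C[C@H]2C[C@@H]([C@@H]1C)C2(C)C)[C@H]1C[C@H]2C[C@@H]([C@@H]1C)C2(C)C | starting material
9 | (E)-4-methylpent-2-enylpotassium (not isolated) | [K+].[CH2-]/C=C/C(C)C | intermediate
10 | B-[(2E)-4-methylpent-2-en-1-yl]diisopinocampheylborane (not isolated) | CC(C)/C=C/CB([C@H]1C[C@H]2C[C@@H]([C@@H]1C)C2(C)C)[C@H]1C[C@H]2C[C@@H]([C@@H]1C)C2(C)C | intermediate
11 | diisopinocampheylborinate ester of 12 (not isolated) | CC#C[C@H](OB([C@H]1C[C@H]2C[C@@H]([C@@H]1C)C2(C)C)[C@H]1C[C@H]2C[C@@H]([C@@H]1C)C2(C)C)[C@@H](C=C)C(C)C | intermediate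
12 | (4R,5R)-5-(propan-2-yl)hept-6-en-2-yn-4-ol | CC#C[C@H](O)[C@@H](C=C)C(C)C | intermediate
13 | O-(9-BBN) borinate and C9-(9-BBN) trialkylborane derived from 12 (not isolated) | CC#C[C@H](OB1C2CCCC1CCC2)[C@@H](CCB1C2CCCC1CCC2)C(C)C | intermediate
14 | (4R,5S,8E)-11-{[tert-butyl(dimethyl)silyl]oxy}-8-methyl-5-(propan-2-yl)undec-8-en-2-yn-4-ol | CC#C[C@H](O)[C@@H](CC/C(C)=C/CCO[Si](C)(C)C(C)(C)C)C(C)C | intermediate
15 | sodium cyclic alkenylalanate, five-membered O–Al–C4=C5–C6 ring (not isolated) | [Na+].COCCO[Al-]1(OCCOC)O[C@H]([C@@H](CC/C(C)=C/CCO[Si](C)(C)C(C)(C)C)C(C)C)C=C1C | intermediate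
16 | (2Z,4R,5S,8E)-11-{[tert-butyl(dimethyl)silyl]oxy}-2-iodo-8-methyl-5-(propan-2-yl)undeca-2,8-dien-4-ol | C/C(I)=C/[C@H](O)[C@@H](CC/C(C)=C/CCO[Si](C)(C)C(C)(C)C)C(C)C | intermediate
17 | acetate of 16 | C/C(I)=C/[C@H](OC(C)=O)[C@@H](CC/C(C)=C/CCO[Si](C)(C)C(C)(C)C)C(C)C | intermediate
18 | (2Z,4R,5S,8E)-11-hydroxy-2-iodo-8-methyl-5-(propan-2-yl)undeca-2,8-dien-4-yl acetate | C/C(I)=C/[C@H](OC(C)=O)[C@@H](CC/C(C)=C/CCO)C(C)C | intermediate
19 | (2Z,4R,5S,8E)-2-iodo-8-methyl-11-oxo-5-(propan-2-yl)undeca-2,8-dien-4-yl acetate | C/C(I)=C/[C@H](OC(C)=O)[C@@H](CC/C(C)=C/CC=O)C(C)C | intermediate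
20 | Z-alkenylchromium dichloride from 19 (not isolated) | C/C([Cr](Cl)Cl)=C/[C@H](OC(C)=O)[C@@H](CC/C(C)=C/CC=O)C(C)C | intermediate
21 | dichlorochromium alkoxide of 22 (not isolated) | Cl[Cr](Cl)O[C@H]1C/C=C(\C)CC[C@@H](C(C)C)[C@@H](OC(C)=O)/C=C\1C | intermediate
22 | (1R,2Z,4S,6E,10S)-4-hydroxy-3,7-dimethyl-10-(propan-2-yl)cyclodeca-2,6-dien-1-yl acetate | O[C@H]1C/C=C(\C)CC[C@@H](C(C)C)[C@@H](OC(C)=O)/C=C\1C | intermediate
23 | angelic acid, (Z)-2-methylbut-2-enoic acid | C/C=C(/C)C(=O)O | starting material
24 | angelic 2,4,6-trichlorobenzoic anhydride (not isolated) | C/C=C(/C)C(=O)OC(=O)c1c(Cl)cc(Cl)cc1Cl | intermediate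
25 | (1R,2Z,4S,6E,10S)-3,7-dimethyl-4-{[(2Z)-2-methylbut-2-enoyl]oxy}-10-(propan-2-yl)cyclodeca-2,6-dien-1-yl acetate | C/C=C(/C)C(=O)O[C@H]1C/C=C(\C)CC[C@@H](C(C)C)[C@@H](OC(C)=O)/C=C\1C | target

**Step count and risks**

Total steps: 11. Longest linear sequence: 9 steps (5 to 25 through steps 3–11, and equally 1 to 25 through steps 1, 2 and 5–11).

Steps most likely to fail:

**Step 10.** The strained transition state may be looser than the allylic-strain model, so that the alkenylchromium adds to both faces of the aldehyde (poor facial selectivity at C3).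
- The fallback sets out from 19 and moves control of C3 from the C–C bond formation to a reagent-controlled reduction.
- The cyclisation is still run, and the mixture of 22 and its C3 epimer F1 is oxidised with MnO2 in CH2Cl2 to the ten-membered Z-enone F2, in which C3 is no longer stereogenic.
- Corey–Bakshi–Shibata reduction of F2 follows, with catecholborane and (R)-1-methyl-3,3-diphenyltetrahydro-1H,3H-pyrrolo[1,2-c][1,3,2]oxazaborole in toluene at −78 °C. The α-branched alkenyl side acts as the large group, so this should give 3S and come back to the route at 22.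

**Step 5.** The excess borane needed for the free hydroxyl may also hydroborate the internal alkyne (loss of chemoselectivity).
- The fallback sets out from 12 and masks the hydroxyl with a bulky group that shields the alkyne and allows one equivalent of borane.
- TESCl and imidazole in CH2Cl2 give the triethylsilyl ether F3.
- 9-BBN-H (1.05 equiv) gives the trialkylborane F4.
- Coupling with 4 under the same PdCl2(dppf)/Cs2CO3 system gives the bis-silyl ether F5.
- Pyridinium p-toluenesulfonate in MeOH at 0 °C removes the secondary triethylsilyl group selectively and comes back to the route at 14.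

**Step 11.** Slow acylation of the hindered allylic alcohol at 75 °C may allow Z-to-E isomerisation of the angeloyl unit, acetyl migration from O6 to O3, or Cope rearrangement of the 1,5-diene.
- The fallback sets out from 22 and builds the Z-enoate on the ester at low temperature.
- 2-[Bis(2,2,2-trifluoroethoxy)phosphoryl]propanoic acid F6 is made by LiOH hydrolysis of its commercial ethyl ester.
- F6 is coupled with 22 using N,N'-dicyclohexylcarbodiimide and catalytic 4-(dimethylamino)pyridine in CH2Cl2 at 0 °C to give the phosphonate ester F7.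
- Still–Gennari olefination of F7 (KN(SiMe3)2, 18-crown-6, THF, −78 °C, then acetaldehyde) should give the Z-2-methylbut-2-enoate and come back to the route at 25.

**Further compounds**

F1 | step 10 | (1R,2Z,4R,6E,10S)-4-hydroxy-3,7-dimethyl-10-(propan-2-yl)cyclodeca-2,6-dien-1-yl acetate (C3 epimer of 22) | O[C@@H]1C/C=C(\C)CC[C@@H](C(C)C)[C@@H](OC(C)=O)/C=C\1C
F2 | step 10 | (1R,2Z,6E,10S)-3,7-dimethyl-4-oxo-10-(propan-2-yl)cyclodeca-2,6-dien-1-yl acetate | O=C1C/C=C(\C)CC[C@@H](C(C)C)[C@@H](OC(C)=O)/C=C\1C
F3 | step 5 | triethylsilyl ether of 12 | CC#C[C@H](O[Si](CC)(CC)CC)[C@@H](C=C)C(C)C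
F4 | step 5 | C9-(9-BBN) trialkylborane from F3 | CC#C[C@H](O[Si](CC)(CC)CC)[C@@H](CCB1C2CCCC1CCC2)C(C)C
F5 | step 5 | O6-triethylsilyl ether of 14 | CC#C[C@H](O[Si](CC)(CC)CC)[C@@H](CC/C(C)=C/CCO[Si](C)(C)C(C)(C)C)C(C)C
F6 | step 11 | 2-[bis(2,2,2-trifluoroethoxy)phosphoryl]propanoic acid | CC(C(=O)O)P(=O)(OCC(F)(F)F)OCC(F)(F)F
F7 | step 11 | O3 2-[bis(2,2,2-trifluoroethoxy)phosphoryl]propanoate of 22 (epimers at the phosphorus-bearing carbon) | CC(C(=O)O[C@H]1C/C=C(\C)CC[C@@H](C(C)C)[C@@H](OC(C)=O)/C=C\1C)P(=O)(OCC(F)(F)F)OCC(F)(F)F
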